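**Plan**

- The two isobutyrate C–O bonds are cut first (both esters go on last, in place of silyl ethers). The oxirane is then cut at its quaternary C–CH2 bond and its CH2–O bond, leaving an aryl silyloxymethyl ketone and a one-carbon sulfoxonium ylide.
- The ketone is cut at its α C–O bond back to the aryl methyl ketone, and the aryl–acetyl bond back to 4-methoxy-3-methylphenol.
- Enabling feature: the oxirane is terminal and 2,2-disubstituted, and its fully substituted carbon carries the benzene ring and a CH2–O arm. That carbon is therefore a masked ketone carbonyl and the ring CH2 a transferable methylene.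
- Forward: the benzene ring is bought; acetyl is placed ortho to the phenol oxygen, the phenol is silylated and the methyl ketone is α-oxygenated. The oxirane, the only ring made, closes in step 6, and a one-pot silyl-to-isobutyryl exchange ends the route.
- The single stereocentre (S) is set in step 6 by the chiral lanthanum–lithium binaphthoxide catalyst; no later step breaks a bond at that carbon.

Key step: step 6

Assumption: with the (S)-binaphthoxide complex the ylide is taken to attack the carbonyl face that leads to (S)-11, by analogy with aryl methyl ketones (aryl as the large group, CH2OSi as the small one). The sense is to be checked on the first run against material from the fallback to step 6, and the (R)-complex is to be used if the mirror image forms.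

Assumption: 4-methoxy-3-methylphenol, trimethylsulfoxonium iodide, (S)-BINOL, La(OiPr)3 and tris(2,4,6-trimethoxyphenyl)phosphine (oxidised to its oxide with H2O2) are taken as purchasable.

**Route**

Step 1
Reactants: 1 4-methoxy-3-methylphenol
Product: 4 1-(2-hydroxy-5-methoxy-4-methylphenyl)ethan-1-one, via 4-methoxy-3-methylphenyl acetate 2 (not isolated), via difluoroboron chelate 3 (not isolated)
Conditions: AcOH, BF3·OEt2, 90 °C; then H2O/EtOH, 60 °C
Reagents that add atoms: acetic acid, CC(=O)O
Why: BF3 promotes O-acetylation followed by Fries rearrangement, and because the para position is blocked by OMe and the ortho-hydroxy ketone is trapped as its boron chelate, the acetyl group should settle ortho to the phenol oxygen at the unhindered carbon para to the ring methyl rather than between OH and CH3.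

Step 2
Reactants: 4 1-(2-hydroxy-5-methoxy-4-methylphenyl)ethan-1-one
Product: 5 1-[5-methoxy-4-methyl-2-(triisopropylsilyloxy)phenyl]ethan-1-one
Conditions: TIPSCl, imidazole, DMAP (cat.), DMF, 40 °C
Reagents that add atoms: chlorotriisopropylsilane, CC(C)[Si](Cl)(C(C)C)C(C)C
Why: Imidazole-promoted silylation of the phenol (silyl ether formation) masks the acidic OH as a bulky, base-stable triisopropylsilyl ether that the later enolisation, peracid and ylide steps should leave intact.

Step 3
Reactants: 5 1-[5-methoxy-4-methyl-2-(triisopropylsilyloxy)phenyl]ethan-1-one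
Product: 6 tert-butyl({1-[5-methoxy-4-methyl-2-(triisopropylsilyloxy)phenyl]ethenyl}oxy)dimethylsilane
Conditions: TBSOTf, Et3N, CH2Cl2, 0 °C
Reagents that add atoms: tert-butyldimethylsilyl trifluoromethanesulfonate, CC(C)(C)[Si](C)(C)OS(=O)(=O)C(F)(F)F
Why: Soft enolisation with a silyl triflate and Et3N (silyl enol ether formation) can remove a proton only from the methyl group, so a single terminal enol ether should result.

Step 4
Reactants: 6 tert-butyl({1-[5-methoxy-4-methyl-2-(triisopropylsilyloxy)phenyl]ethenyl}oxy)dimethylsilane
Product: 8 2-(tert-butyldimethylsilyloxy)-1-[5-methoxy-4-methyl-2-(triisopropylsilyloxy)phenyl]ethan-1-one, via silyloxy oxirane 7 (not isolated)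
Conditions: mCPBA, NaHCO3, CH2Cl2, −10 to 0 °C
Reagents that add atoms: 3-chloroperoxybenzoic acid, OOC(=O)c1cccc(Cl)c1
Why: Rubottom oxidation: the peracid should epoxidise the electron-rich enol ether C=C far faster than it attacks the arene or the product ketone, and the silyloxy oxirane opens with 1,4-migration of silicon from the carbonyl oxygen to the new α-oxygen to give the α-silyloxy ketone directly.

Step 5
Reactants: 9 trimethylsulfoxonium iodide
Product: 10 dimethylsulfoxonium methylide (THF solution)
Conditions: NaH, THF, reflux; clear solution titrated and used as such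
Reagents that add atoms: none
Why: Deprotonation of the sulfoxonium salt by NaH is the standard generation of the Corey–Chaykovsky methylide, which carries the CH2 unit for the oxirane.

Step 6
Reactants: 8 2-(tert-butyldimethylsilyloxy)-1-[5-methoxy-4-methyl-2-(triisopropylsilyloxy)phenyl]ethan-1-one; 10 dimethylsulfoxonium methylide
Product: 11 tert-butyl({(2S)-2-[5-methoxy-4-methyl-2-(triisopropylsilyloxy)phenyl]oxiran-2-yl}methoxy)dimethylsilane
Conditions: 10 (1.2 equiv), LaLi3[(S)-binaphthoxide]3 (5 mol%, from La(OiPr)3, (S)-BINOL, BuLi), (2,4,6-(MeO)3C6H2)3P=O (5 mol%), MS 5Å, THF, rt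
Reagents that add atoms: none
Why: Proposed new method: the ylide carbon of 10, positioned by a lithium binaphthoxide arm, adds to the carbonyl carbon of 8 held on lanthanum, and the metal-bound alkoxide then displaces dimethyl sulfoxide from the adjacent CH2, so the quaternary C–CH2 bond and the CH2–O bond form in one operation. The closest known reaction is the Corey–Chaykovsky epoxidation of aryl and alkyl methyl ketones with dimethylsulfoxonium methylide under this LaLi3(binaphthoxide)3/triarylphosphine oxide system; an α-silyloxy, ortho-substituted aryl ketone goes beyond the substrates shown for it. The oxirane closes in a 3-exo-tet mode. The new quaternary stereocentre is set by catalyst control, the (S)-binaphthoxide pocket selecting the carbonyl face on which the bulky ortho-silyloxyaryl group takes the place of the large substituent and the CH2OSi arm that of the small, methyl-like one. The step needs enantioface selectivity and a single clean methylene transfer: the size gap between the two ketone substituents serves the first, while silyl rather than acyl protection (no ester for the ylide to attack), the slow-migrating triisopropylsilyl group on the phenol and only 1.2 equiv of ylide at room temperature (no second transfer to an oxetane) serve the second.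

Step 7
Reactants: 11 tert-butyl({(2S)-2-[5-methoxy-4-methyl-2-(triisopropylsilyloxy)phenyl]oxiran-2-yl}methoxy)dimethylsilane
Product: 12 {(2S)-2-[5-methoxy-4-methyl-2-(2-methylpropanoyloxy)phenyl]oxiran-2-yl}methyl 2-methylpropanoate
Conditions: (iPrCO)2O (excess), TBAF (slow addition), THF, −20 to 0 °C
Reagents that add atoms: isobutyric anhydride, CC(C)C(=O)OC(=O)C(C)C
Why: Fluoride-induced desilylation in the presence of excess anhydride (one-pot silyl-to-acyl exchange) should cleave first the aryl and then the alkyl silyl ether and acylate each oxyanion as it forms, so that no phenoxide lingers beside the benzylic oxirane; the stereocentre is not touched, and even a Payne shift of the transient alkoxide would be degenerate and return the same enantiomer.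

**Compound list**

1 | 4-methoxy-3-methylphenol | COc1ccc(O)cc1C | starting material
2 | 4-methoxy-3-methylphenyl acetate | COc1ccc(OC(C)=O)cc1C | intermediate (not isolated)
3 | difluoroboron O,O-chelate of ketone 4 (2,2-difluoro-6-methoxy-4,7-dimethyl-1,3,2-benzodioxaborinine, zwitterionic) | COc1cc2c(cc1C)O[B-](F)(F)[O+]=C2C | intermediate (not isolated)
4 | 1-(2-hydroxy-5-methoxy-4-methylphenyl)ethan-1-one | COc1cc(C(C)=O)c(O)cc1C | intermediate
5 | 1-[5-methoxy-4-methyl-2-(triisopropylsilyloxy)phenyl]ethan-1-one | COc1cc(C(C)=O)c(O[Si](C(C)C)(C(C)C)C(C)C)cc1C | intermediate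
6 | tert-butyl({1-[5-methoxy-4-methyl-2-(triisopropylsilyloxy)phenyl]ethenyl}oxy)dimethylsilane | COc1cc(C(=C)O[Si](C)(C)C(C)(C)C)c(O[Si](C(C)C)(C(C)C)C(C)C)cc1C | intermediate
7 | racemic tert-butyl({2-[5-methoxy-4-methyl-2-(triisopropylsilyloxy)phenyl]oxiran-2-yl}oxy)dimethylsilane | COc1cc(C2(O[Si](C)(C)C(C)(C)C)CO2)c(O[Si](C(C)C)(C(C)C)C(C)C)cc1C | intermediate (not isolated)
8 | 2-(tert-butyldimethylsilyloxy)-1-[5-methoxy-4-methyl-2-(triisopropylsilyloxy)phenyl]ethan-1-one | COc1cc(C(=O)CO[Si](C)(C)C(C)(C)C)c(O[Si](C(C)C)(C(C)C)C(C)C)cc1C | intermediate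
9 | trimethylsulfoxonium iodide | C[S+](C)(C)=O.[I-] | starting material
10 | dimethylsulfoxonium methylide | C[S+](C)(=O)[CH2-] | intermediate
11 | tert-butyl({(2S)-2-[5-methoxy-4-methyl-2-(triisopropylsilyloxy)phenyl]oxiran-2-yl}methoxy)dimethylsilane | COc1cc([C@@]2(CO[Si](C)(C)C(C)(C)C)CO2)c(O[Si](C(C)C)(C(C)C)C(C)C)cc1C | intermediate
12 | {(2S)-2-[5-methoxy-4-methyl-2-(2-methylpropanoyloxy)phenyl]oxiran-2-yl}methyl 2-methylpropanoate | COc1cc([C@@]2(COC(=O)C(C)C)CO2)c(OC(=O)C(C)C)cc1C | target

**Step count**

Total steps: 7 (steps 1–4, 6 and 7 in line; step 5 is a one-step side branch).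
Longest linear sequence: 6 steps (1, 2, 3, 4, 6, 7).

**Steps most likely to fail**

1. Step 6. The catalyst pocket may fail to distinguish the ortho-silyloxyaryl group from the CH2OSi arm (poor enantioface selection). Addition to the hindered carbonyl may be slow, or silicon may shift onto the intermediate alkoxide before ring closure. Fallback with known chemistry, setting out from 8 and returning at 12:
   - Wittig methylenation of 8 (Ph3PCH3Br, KOtBu, THF) gives the alkene tert-butyl({2-[5-methoxy-4-methyl-2-(triisopropylsilyloxy)phenyl]prop-2-en-1-yl}oxy)dimethylsilane F1.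
   - Mild acid methanolysis (CSA cat., MeOH/CH2Cl2, 0 °C) removes only the alkyl silyl ether and gives the allylic alcohol 2-[5-methoxy-4-methyl-2-(triisopropylsilyloxy)phenyl]prop-2-en-1-ol F2.
   - Sharpless asymmetric epoxidation (Ti(OiPr)4, D-(−)-diisopropyl tartrate, tBuOOH, MS 4Å, CH2Cl2, −20 °C) uses the tartrate enantiomer that leads 2-substituted allyl alcohols into the (R)-glycidol series. It should give the epoxy alcohol {(2R)-2-[5-methoxy-4-methyl-2-(triisopropylsilyloxy)phenyl]oxiran-2-yl}methanol F3. The descriptor is R only because the free CH2OH arm ranks below the ring CH2; the spatial arrangement is that of the target.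
   - Acylation with isobutyric anhydride, Et3N and DMAP gives the ester {(2S)-2-[5-methoxy-4-methyl-2-(triisopropylsilyloxy)phenyl]oxiran-2-yl}methyl 2-methylpropanoate F4.
   - TBAF in the presence of isobutyric anhydride then exchanges the aryl silyl ether for the second isobutyrate and gives 12.

2. Step 7. If acylation lags behind desilylation, the free phenoxide can open the benzylic oxirane. Fluoride or carboxylate may also attack the oxirane, or the acyl group may shift between the two oxygens. Fallback, setting out from 11 and returning at 12, replaces the one-pot exchange by a staged one in which the phenol oxygen is capped first and never freed again: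
   - One equivalent of TBAF added at −40 °C to 11 and isobutyric anhydride cleaves only the more labile aryl–O–Si bond and gives 2-[(2S)-2-{[(tert-butyldimethylsilyl)oxy]methyl}oxiran-2-yl]-4-methoxy-5-methylphenyl 2-methylpropanoate F5.
   - TBAF buffered with AcOH (THF, rt) removes the alkyl silyl ether under near-neutral conditions and gives 2-[(2R)-2-(hydroxymethyl)oxiran-2-yl]-4-methoxy-5-methylphenyl 2-methylpropanoate F6.
   - Isobutyric anhydride, Et3N and DMAP (CH2Cl2, 0 °C) then give 12.

3. Step 4. Acid-induced loss of silicon from the silyloxy oxirane may give ketol mixtures, and the peracid may cause Baeyer–Villiger oxidation of the electron-rich aryl ketone or oxidise the ring. Fallback, setting out from 5 and returning at 8, replaces oxidation by halogenation and substitution: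
   - α-Bromination of 5 with PhNMe3Br3 in THF gives 2-bromo-1-[5-methoxy-4-methyl-2-(triisopropylsilyloxy)phenyl]ethan-1-one F7.
   - Displacement with HCO2Cs in DMF gives 2-[5-methoxy-4-methyl-2-(triisopropylsilyloxy)phenyl]-2-oxoethyl formate F8.
   - Methanolysis (MeOH, NaHCO3, 0 °C) gives the ketol 2-hydroxy-1-[5-methoxy-4-methyl-2-(triisopropylsilyloxy)phenyl]ethan-1-one F9.
   - TBSCl and imidazole in DMF then give 8.

Further compounds
F1 | step 6 | tert-butyl({2-[5-methoxy-4-methyl-2-(triisopropylsilyloxy)phenyl]prop-2-en-1-yl}oxy)dimethylsilane | COc1cc(C(=C)CO[Si](C)(C)C(C)(C)C)c(O[Si](C(C)C)(C(C)C)C(C)C)cc1C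
F2 | step 6 | 2-[5-methoxy-4-methyl-2-(triisopropylsilyloxy)phenyl]prop-2-en-1-ol | COc1cc(C(=C)CO)c(O[Si](C(C)C)(C(C)C)C(C)C)cc1C
F3 | step 6 | {(2R)-2-[5-methoxy-4-methyl-2-(triisopropylsilyloxy)phenyl]oxiran-2-yl}methanol | COc1cc([C@@]2(CO)CO2)c(O[Si](C(C)C)(C(C)C)C(C)C)cc1C
F4 | step 6 | {(2S)-2-[5-methoxy-4-methyl-2-(triisopropylsilyloxy)phenyl]oxiran-2-yl}methyl 2-methylpropanoate | COc1cc([C@@]2(COC(=O)C(C)C)CO2)c(O[Si](C(C)C)(C(C)C)C(C)C)cc1C
F5 | step 7 | 2-[(2S)-2-{[(tert-butyldimethylsilyl)oxy]methyl}oxiran-2-yl]-4-methoxy-5-methylphenyl 2-methylpropanoate | COc1cc([C@@]2(CO[Si](C)(C)C(C)(C)C)CO2)c(OC(=O)C(C)C)cc1C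
F6 | step 7 | 2-[(2R)-2-(hydroxymethyl)oxiran-2-yl]-4-methoxy-5-methylphenyl 2-methylpropanoate | COc1cc([C@@]2(CO)CO2)c(OC(=O)C(C)C)cc1C
F7 | step 4 | 2-bromo-1-[5-methoxy-4-methyl-2-(triisopropylsilyloxy)phenyl]ethan-1-one | COc1cc(C(=O)CBr)c(O[Si](C(C)C)(C(C)C)C(C)C)cc1C
F8 | step 4 | 2-[5-methoxy-4-methyl-2-(triisopropylsilyloxy)phenyl]-2-oxoethyl formate | COc1cc(C(=O)COC=O)c(O[Si](C(C)C)(C(C)C)C(C)C)cc1C
F9 | step 4 | 2-hydroxy-1-[5-methoxy-4-methyl-2-(triisopropylsilyloxy)phenyl]ethan-1-one | COc1cc(C(=O)CO)c(O[Si](C(C)C)(C(C)C)C(C)C)cc1C
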